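The cyclobutane of the target is meso: a mirror plane bisects the C1–C2 bond (methines carrying CO2H) and the C3–C4 bond (quaternary carbons carrying methyl and a 4-methoxy-3-methyl-2-pyranon-6-yl ring), so the four-membered ring is the syn head-to-head dimer of one (E)-3-(pyranonyl)but-2-enoic acid. Both acid units are therefore esterified onto the peri oxygens of 1,8-dihydroxynaphthalene, and irradiation of this bis(enoate) joins C1–C2 and C3–C4 in one intramolecular [2+2] photocycloaddition, setting all four stereocentres. Mild hydrolysis then releases the diacid and returns the template.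

Key step: step 7

Remark on numbering and configuration: cyclobutane atoms are numbered as in the diacid name (C1, C2 = CH–CO2H; C3, C4 = C(CH3)(pyranonyl)). The target is the meso (1R,2S,3R,4S) isomer, with both methyls and both carboxyls on one face of the ring and both pyranones on the other.
Assumption: ethyl glyoxylate is used as the monomer, freshly distilled from its commercial toluene solution.

Step 1
Reactants: 1 4-hydroxy-3,6-dimethyl-2H-pyran-2-one
Product: 2 4-methoxy-3,6-dimethyl-2H-pyran-2-one
Conditions: Me2SO4, K2CO3, acetone, reflux
Reagents that add atoms: dimethyl sulfate COS(=O)(=O)OC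
Why: Williamson-type O-alkylation of a vinylogous acid: the pyranolate formed with K2CO3 should be methylated by dimethyl sulfate on the 4-oxygen, the site that keeps the 2-pyranone lactone, as is usual for 4-hydroxy-2-pyranones under these conditions.

Step 2
Reactants: 2 4-methoxy-3,6-dimethyl-2H-pyran-2-one
Product: 4 6-ethyl-4-methoxy-3-methyl-2H-pyran-2-one, via lithium dienolate 3 (not isolated)
Conditions: LiN(iPr)2 (1.05 equiv), THF, −78 °C; then MeI, −78 to −40 °C
Reagents that add atoms: iodomethane CI
Why: Alkylation of an extended (vinylogous) lactone enolate: with C3 blocked by its methyl group the amide base should remove a proton from the 6-methyl group, and dienolate 3 is methylated at the exocyclic carbon, which restores the pyranone; one equivalent of base at −78 °C limits a second methylation.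

Step 3
Reactants: 4 6-ethyl-4-methoxy-3-methyl-2H-pyran-2-one; 5 ethyl glyoxylate
Product: 7 ethyl 2-hydroxy-3-(4-methoxy-3-methyl-2-oxo-2H-pyran-6-yl)butanoate (mixture of diastereomers), via lithium dienolate 6 (not isolated)
Conditions: LiN(iPr)2, THF, −78 °C; then 5, −78 °C; AcOH quench
Reagents that add atoms: none
Why: Vinylogous aldol addition: the exocyclic carbon of dienolate 6 should add to the very electrophilic aldehyde of monomeric ethyl glyoxylate at −78 °C, and the two stereocentres formed (mixture of diastereomers, racemic) need no control because step 4 removes both.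

Step 4
Reactants: 7 ethyl 2-hydroxy-3-(4-methoxy-3-methyl-2-oxo-2H-pyran-6-yl)butanoate
Product: 9 ethyl (E)-3-(4-methoxy-3-methyl-2-oxo-2H-pyran-6-yl)but-2-enoate, via 2-mesyloxy ester 8 (not isolated)
Conditions: MsCl, Et3N, CH2Cl2, 0 °C; then DBU, 0 °C to rt
Reagents that add atoms: none
Why: Mesylation followed by E1cB elimination: the proton on the carbon that bears the pyranone is vinylogously acidic, so DBU should expel methanesulfonate from 8 to give the enoate conjugated with both the ester and the pyranone, and equilibration under the basic conditions favours the E isomer with the ester trans to the pyranone ring.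

Step 5
Reactants: 9 ethyl (E)-3-(4-methoxy-3-methyl-2-oxo-2H-pyran-6-yl)but-2-enoate
Product: 10 (E)-3-(4-methoxy-3-methyl-2-oxo-2H-pyran-6-yl)but-2-enoic acid
Conditions: Me3SnOH, ClCH2CH2Cl, 70 °C; then 1 M HCl wash
Reagents that add atoms: trimethyltin hydroxide C[Sn](C)(C)O
Why: Ester hydrolysis by trimethyltin hydroxide: the neutral tin hydroxide should deliver its oxygen to the unhindered ethyl ester to give the tin carboxylate (freed by the acid wash) without the free hydroxide that could open the pyranone lactone or move the double bond.

Step 6
Reactants: 10 (E)-3-(4-methoxy-3-methyl-2-oxo-2H-pyran-6-yl)but-2-enoic acid (2.2 equiv); 11 1,8-dihydroxynaphthalene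
Product: 13 naphthalene-1,8-diyl bis[(E)-3-(4-methoxy-3-methyl-2-oxo-2H-pyran-6-yl)but-2-enoate], via 8-hydroxynaphthalen-1-yl monoester 12 (not isolated)
Conditions: DCC, DMAP (cat.), CH2Cl2, 0 °C to rt, argon
Reagents that add atoms: none
Why: Double Steglich esterification: DCC converts 10 into its O-acylisourea, DMAP passes the acyl group to each peri hydroxyl in turn by way of monoester 12, and the nearly neutral conditions avoid the ketene or dienolate pathways that would isomerise the E enoate.

Step 7
Reactants: 13 naphthalene-1,8-diyl bis[(E)-3-(4-methoxy-3-methyl-2-oxo-2H-pyran-6-yl)but-2-enoate]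
Product: 14 naphthalene-1,8-diyl (1R,2S,3R,4S)-3,4-dimethyl-3,4-bis(4-methoxy-3-methyl-2-oxo-2H-pyran-6-yl)cyclobutane-1,2-dicarboxylate (cyclic diester, meso)
Conditions: hν (365 nm LED), degassed CH2Cl2 (5 mM), rt
Reagents that add atoms: none
Why: Direct excitation at 365 nm is absorbed only by the extended pyranonyl-enoate chromophore; the excited arm adds to the ground-state arm stacked beside it, an intramolecular [2+2] photocycloaddition of the kind known for cinnamate-type diesters held on 1,8-dihydroxynaphthalene (template-directed photodimerisation), applied here to a β-methyl β-pyranonyl enoate. Where the addition is stepwise, the two α-carbons should join first (C1–C2, a 9-exo-trig closure of the temporary nine-membered diester ring), because this leaves the radical centres on the β-carbons, each tertiary and delocalised into its pyranone; recombination of this 1,4-diradical then closes the cyclobutane through the quaternary C3–C4 bond. The peri oxygens hold the two acyl chains parallel and in register, so the union is head-to-head and unlike faces of the two alkenes meet, which places the two ester carbons cis at C1/C2 (the nine-membered bridge allows nothing else) and the two pyranones cis at C3/C4. The trans relation of each ester carbon to the pyranone on its neighbouring quaternary carbon (cis to methyl) is carried over from the E geometry of each arm, so the four stereocentres of the meso (1R,2S,3R,4S) adduct follow from alkene geometry plus syn stacking. The step needs head-to-head regiochemistry, syn facial pairing and ring closure that outruns E→Z isomerisation and bond rotation in the diradical; the rigid tether, unsensitised (short-lived singlet) excitation and exclusion of oxygen serve this, and since 14 has lost the long-wavelength chromophore it should be neither cleaved back nor drawn into pyranone photochemistry at 365 nm.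

Step 8
Reactants: 14 naphthalene-1,8-diyl (1R,2S,3R,4S)-3,4-dimethyl-3,4-bis(4-methoxy-3-methyl-2-oxo-2H-pyran-6-yl)cyclobutane-1,2-dicarboxylate
Product: 16 (1R,2S,3R,4S)-3,4-dimethyl-3,4-bis(4-methoxy-3-methyl-2-oxo-2H-pyran-6-yl)cyclobutane-1,2-dicarboxylic acid (target CNP0574758.1), via mono(8-hydroxynaphthalen-1-yl) half-ester 15 (not isolated)
Conditions: LiOH·H2O, THF/H2O, 0 °C; then 1 M HCl to pH 2
Reagents that add atoms: lithium hydroxide [Li+].[OH-]
Why: Saponification of aryl esters by acyl–oxygen cleavage: the two naphthyl esters, activated by the naphtholate leaving group, should react with hydroxide at 0 °C far faster than the pyranone carbonyls (deactivated as vinylogous carbonates by the 4-methoxy group), the carboxylates formed shield C1 and C2 from enolisation, and the four stereocentres are carried through unchanged.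

Compound list
1 | 4-hydroxy-3,6-dimethyl-2H-pyran-2-one | Cc1cc(O)c(C)c(=O)o1 | starting material
2 | 4-methoxy-3,6-dimethyl-2H-pyran-2-one | COc1cc(C)oc(=O)c1C | intermediate
3 | lithium 4-methoxy-3-methyl-6-methylidene-6H-pyran-2-olate (lithium dienolate of 2, not isolated) | C=C1C=C(OC)C(C)=C(O[Li])O1 | intermediate
4 | 6-ethyl-4-methoxy-3-methyl-2H-pyran-2-one | CCc1cc(OC)c(C)c(=O)o1 | intermediate
5 | ethyl glyoxylate | CCOC(=O)C=O | starting material
6 | lithium 6-ethylidene-4-methoxy-3-methyl-6H-pyran-2-olate (lithium dienolate of 4, not isolated, alkene geometry not defined) | CC=C1C=C(OC)C(C)=C(O[Li])O1 | intermediate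
7 | ethyl 2-hydroxy-3-(4-methoxy-3-methyl-2-oxo-2H-pyran-6-yl)butanoate (racemic mixture of diastereomers) | CCOC(=O)C(O)C(C)c1cc(OC)c(C)c(=O)o1 | intermediate
8 | ethyl 2-(methanesulfonyloxy)-3-(4-methoxy-3-methyl-2-oxo-2H-pyran-6-yl)butanoate (not isolated) | CCOC(=O)C(OS(C)(=O)=O)C(C)c1cc(OC)c(C)c(=O)o1 | intermediate
9 | ethyl (E)-3-(4-methoxy-3-methyl-2-oxo-2H-pyran-6-yl)but-2-enoate | CCOC(=O)/C=C(C)/c1cc(OC)c(C)c(=O)o1 | intermediate
10 | (E)-3-(4-methoxy-3-methyl-2-oxo-2H-pyran-6-yl)but-2-enoic acid | OC(=O)/C=C(C)/c1cc(OC)c(C)c(=O)o1 | intermediate
11 | 1,8-dihydroxynaphthalene (naphthalene-1,8-diol) | Oc1cccc2cccc(O)c12 | starting material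
12 | 8-hydroxynaphthalen-1-yl (E)-3-(4-methoxy-3-methyl-2-oxo-2H-pyran-6-yl)but-2-enoate (monoester, not isolated) | COc1cc(/C(C)=C/C(=O)Oc2cccc3cccc(O)c23)oc(=O)c1C | intermediate
13 | naphthalene-1,8-diyl bis[(E)-3-(4-methoxy-3-methyl-2-oxo-2H-pyran-6-yl)but-2-enoate] | COc1cc(/C(C)=C/C(=O)Oc2cccc3cccc(OC(=O)/C=C(C)/c4cc(OC)c(C)c(=O)o4)c23)oc(=O)c1C | intermediate
14 | naphthalene-1,8-diyl (1R,2S,3R,4S)-3,4-dimethyl-3,4-bis(4-methoxy-3-methyl-2-oxo-2H-pyran-6-yl)cyclobutane-1,2-dicarboxylate (meso; methyls and ester carbons on one face, pyranones on the other) | COc1cc([C@@]2(C)[C@@H]3C(=O)Oc4cccc5cccc(OC(=O)[C@@H]3[C@@]2(C)c2cc(OC)c(C)c(=O)o2)c45)oc(=O)c1C | intermediate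
15 | mono(8-hydroxynaphthalen-1-yl) ester of diacid 16 (racemic half-ester, relative configuration as in 14, not isolated) | COc1cc([C@@]2(C)[C@H](C(=O)O)[C@H](C(=O)Oc3cccc4cccc(O)c34)[C@@]2(C)c2cc(OC)c(C)c(=O)o2)oc(=O)c1C | intermediate
16 | (1R,2S,3R,4S)-3,4-dimethyl-3,4-bis(4-methoxy-3-methyl-2-oxo-2H-pyran-6-yl)cyclobutane-1,2-dicarboxylic acid (meso) | COc1cc([C@@]2(C)[C@H](C(=O)O)[C@H](C(=O)O)[C@@]2(C)c2cc(OC)c(C)c(=O)o2)oc(=O)c1C | target

Total step count: 8. Longest linear sequence: 8 steps (1 to 16); 5 and 11 enter as purchased materials.

Steps most likely to fail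

Step 7. The cycloaddition must create two adjacent quaternary carbons. If closure is slow, the excited arm may relax by E→Z isomerisation, the intermediate diradical may rotate or revert, or mis-registered conformers may react; each of these erodes the single meso diastereomer. A change of medium (irradiating 13 as a crystalline film) would be tried first. The fallback itself replaces the covalent tether by a lattice template and sets out from 10. Crystallisation of 10 with half an equivalent of ethane-1,2-diamine from ethanol should give ethane-1,2-diammonium bis[(E)-3-(4-methoxy-3-methyl-2-oxo-2H-pyran-6-yl)but-2-enoate] F1, in which the salt bridges pair the enoates head-to-head. Irradiation of the powdered salt at 365 nm is a topochemical [2+2] photodimerisation of the kind known for diamine double salts of cinnamic acids. It should give ethane-1,2-diammonium (1R,2S,3R,4S)-3,4-dimethyl-3,4-bis(4-methoxy-3-methyl-2-oxo-2H-pyran-6-yl)cyclobutane-1,2-dicarboxylate F2. Acidification with dilute HCl would release the diacid, so the fallback comes back to the route at 16.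

Step 3. The aldol addition may stall or reverse (retro-aldol of the lithium aldolate on warming), the dienolate may be quenched by oligomeric or hydrated glyoxylate, or it may add to a second pyranone in a Michael sense. The fallback sets out from 4 and replaces the aldol by acylation and reduction. Dienolate 6, generated with two equivalents of LiN(iPr)2 in THF at −78 °C, would be acylated with diethyl oxalate (Claisen condensation) to give ethyl 3-(4-methoxy-3-methyl-2-oxo-2H-pyran-6-yl)-2-oxobutanoate F3. Reduction of its ketone with NaBH4 in ethanol at −20 °C should then give the hydroxy ester, so the fallback comes back to the route at 7.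

Step 8. Hydroxide may attack the pyranone lactones in competition with the aryl esters, or the base may epimerise C1/C2 before the carboxylates have formed. The fallback sets out from 14 and separates template removal from acid liberation. Transesterification with allyl alcohol (K2CO3, allyl alcohol/THF, rt) should give diallyl (1R,2S,3R,4S)-3,4-dimethyl-3,4-bis(4-methoxy-3-methyl-2-oxo-2H-pyran-6-yl)cyclobutane-1,2-dicarboxylate F4 and return 11. Any alkoxide addition to a pyranone is reversible, unlike attack by hydroxide. Deallylation with Pd(PPh3)4 (zerovalent palladium) and morpholine in THF at rt (Tsuji–Trost allyl transfer) would then free the diacid under neutral conditions, so the fallback comes back to the route at 16.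

Further compounds
F1 | step 7 | ethane-1,2-diammonium bis[(E)-3-(4-methoxy-3-methyl-2-oxo-2H-pyran-6-yl)but-2-enoate] | [NH3+]CC[NH3+].COc1cc(/C(C)=C/C(=O)[O-])oc(=O)c1C.COc1cc(/C(C)=C/C(=O)[O-])oc(=O)c1C
F2 | step 7 | ethane-1,2-diammonium (1R,2S,3R,4S)-3,4-dimethyl-3,4-bis(4-methoxy-3-methyl-2-oxo-2H-pyran-6-yl)cyclobutane-1,2-dicarboxylate | [NH3+]CC[NH3+].COc1cc([C@@]2(C)[C@H](C(=O)[O-])[C@H](C(=O)[O-])[C@@]2(C)c2cc(OC)c(C)c(=O)o2)oc(=O)c1C
F3 | step 3 | ethyl 3-(4-methoxy-3-methyl-2-oxo-2H-pyran-6-yl)-2-oxobutanoate (racemic) | CCOC(=O)C(=O)C(C)c1cc(OC)c(C)c(=O)o1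
F4 | step 8 | diallyl (1R,2S,3R,4S)-3,4-dimethyl-3,4-bis(4-methoxy-3-methyl-2-oxo-2H-pyran-6-yl)cyclobutane-1,2-dicarboxylate | COc1cc([C@@]2(C)[C@H](C(=O)OCC=C)[C@H](C(=O)OCC=C)[C@@]2(C)c2cc(OC)c(C)c(=O)o2)oc(=O)c1C
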